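**Plan**

- Retrosynthesis: the ester C(acyl)–O bond is cut first, giving (R)-shikonin and (3Z)-5-methylhexa-3,5-dienoic acid. The quinone C1(carbonyl)–C2 bond is cut next (ring closure; retro-Moore rearrangement to a 2-alkynyl-2-hydroxybenzocyclobutenone). The carbinol–alkyne bond (the later C4–C3 bond) is cut last, giving a symmetric 3,6-disiloxybenzocyclobutenedione and a chiral terminal alkyne.
- Enabling feature: the quinone ring is a benzo-fused C1(=O)–C2(R)=C3(H)–C4(=O) unit on a symmetric 5,8-dioxygenated benzene ring. C1, C4, C4a and C8a are the four-membered ring of a benzocyclobutenedione, C2 and C3 are the two carbons of a terminal alkyne, and ring expansion gives the quinone oxidation level directly.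
- Forward: the benzene ring is bought and the cyclobutene ring is fused on by aryne [2+2] cycloaddition (steps 1–4). The alkyne is added (step 9), the strained ring is opened and reclosed to the quinone ring (step 10), desilylation gives shikonin (step 11), and the acyl chain is joined last (step 15).
- Stereochemistry: the one stereocentre (R) comes from asymmetric transfer hydrogenation of an ynone (step 7) and is never a reacting centre afterwards. The Z-alkene comes from cis-reduction of a conjugated enyne (step 13).

Key step: step 10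

Remark: the carbinol carbon of the target is R (shikonin series); the naphthazarin tautomers interconvert rapidly and are treated as one compound.

**Route**

Step 1
Reactants: 1 2-bromo-1,4-dimethoxybenzene; 2 1,1-diethoxyethene
Product: 5 2,5-dimethoxybicyclo[4.2.0]octa-1,3,5-trien-7-one, via benzyne 3 (not isolated), via diethyl ketal 4 (not isolated)
Conditions: NaNH2, THF, reflux; then 1 M HCl, THF–H2O, rt
Reagents that add atoms: water, O
Why: Stevens-type aryne [2+2] cycloaddition, in which NaNH2 removes the hydrogen between Br and OMe, bromide leaves to give the symmetric aryne 3, the electron-rich ketene acetal adds across the strained triple bond, and the ketal is hydrolysed on acidic work-up.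

Step 2
Reactants: 5 2,5-dimethoxybicyclo[4.2.0]octa-1,3,5-trien-7-one
Product: 7 2,5-dimethoxybicyclo[4.2.0]octa-1,3,5-triene-7,8-dione, via dibromide 6 (not isolated)
Conditions: NBS (2.2 equiv), (PhCO2)2 (5 mol%), PhCF3, reflux; then 50% aq. H2SO4, 60 °C
Reagents that add atoms: water, O
Why: Wohl–Ziegler radical bromination of the doubly activated CH2 (benzylic and alpha to the ketone) followed by hydrolysis of the gem-dibromide is the established passage from benzocyclobutenones to benzocyclobutenediones, and the ring ketone deactivates the dimethoxyarene toward ring bromination.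

Step 3
Reactants: 7 2,5-dimethoxybicyclo[4.2.0]octa-1,3,5-triene-7,8-dione
Product: 8 2,5-dihydroxybicyclo[4.2.0]octa-1,3,5-triene-7,8-dione
Conditions: BBr3 (3 equiv), CH2Cl2, −78 to 0 °C; then H2O
Reagents that add atoms: none
Why: Lewis-acid cleavage of aryl methyl ethers is done here on the simple, acid-stable dione, because demethylation would not be tolerated once the prenyl-bearing side chain is present.

Step 4
Reactants: 8 2,5-dihydroxybicyclo[4.2.0]octa-1,3,5-triene-7,8-dione
Product: 9 2,5-bis(tert-butyldimethylsilyloxy)bicyclo[4.2.0]octa-1,3,5-triene-7,8-dione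
Conditions: TBSOTf (2.4 equiv), 2,6-lutidine, CH2Cl2, −78 to 0 °C
Reagents that add atoms: tert-butyldimethylsilyl trifluoromethanesulfonate, CC(C)(C)[Si](C)(C)OS(=O)(=O)C(F)(F)F
Why: Silylation of the acidic phenols with a silyl triflate and a hindered, non-nucleophilic base, which does not attack the electrophilic 1,2-dione, installs groups that fluoride removes at the end.

Step 5
Reactants: 10 4-methylpent-3-enoic acid
Product: 12 N-methoxy-N,4-dimethylpent-3-enamide, via acyl imidazole 11 (not isolated)
Conditions: CDI, CH2Cl2, rt; then MeNH(OMe)·HCl, rt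
Reagents that add atoms: N,O-dimethylhydroxylamine hydrochloride, CNOC.Cl
Why: Weinreb amide formation through the acyl imidazole runs under nearly neutral conditions, so the beta,gamma-double bond should stay in place.

Step 6
Reactants: 12 N-methoxy-N,4-dimethylpent-3-enamide; 13 ethynyltrimethylsilane
Product: 15 6-methyl-1-(trimethylsilyl)hept-5-en-1-yn-3-one, via lithium acetylide 14 (not isolated)
Conditions: n-BuLi, THF, −78 °C; then 12, −78 to 0 °C; inverse quench into cold 1 M HCl
Reagents that add atoms: none
Why: Weinreb ketone synthesis, in which the chelated tetrahedral intermediate prevents over-addition and the acidic inverse quench keeps the released amine from adding to the ynone.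

Step 7
Reactants: 15 6-methyl-1-(trimethylsilyl)hept-5-en-1-yn-3-one
Product: 16 (3R)-6-methyl-1-(trimethylsilyl)hept-5-en-1-yn-3-ol
Conditions: Ru[(R,R)-TsNCH(Ph)CH(Ph)NH](p-cymene) (1 mol%), i-PrOH, rt
Reagents that add atoms: none
Why: Noyori asymmetric transfer hydrogenation of an alpha,beta-acetylenic ketone with the base-free amido complex of divalent ruthenium, in which the alkynyl group takes the place of the aryl group of an aryl ketone in the concerted hydride/proton transfer, so the (R,R)-ligand should deliver the R alcohol while the isolated alkene and the enolizable CH2 are left alone.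

Step 8
Reactants: 16 (3R)-6-methyl-1-(trimethylsilyl)hept-5-en-1-yn-3-ol
Product: 18 triethyl{[(3R)-6-methylhept-5-en-1-yn-3-yl]oxy}silane, via alkynol 17 (not isolated)
Conditions: K2CO3 (0.2 equiv), MeOH, rt; extraction into CH2Cl2 without concentration; then TESCl, imidazole, 0 °C
Reagents that add atoms: chlorotriethylsilane, CC[Si](Cl)(CC)CC
Why: Methoxide-catalysed protodesilylation of the alkynylsilane and O-silylation are telescoped because alkynol 17 is volatile, and neither operation touches the stereocentre.

Step 9
Reactants: 18 triethyl{[(3R)-6-methylhept-5-en-1-yn-3-yl]oxy}silane; 9 2,5-bis(tert-butyldimethylsilyloxy)bicyclo[4.2.0]octa-1,3,5-triene-7,8-dione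
Product: 20 2,5-bis(tert-butyldimethylsilyloxy)-8-hydroxy-8-[(3R)-6-methyl-3-(triethylsilyloxy)hept-5-en-1-yn-1-yl]bicyclo[4.2.0]octa-1,3,5-trien-7-one (both C8 epimers), via lithium acetylide 19 (not isolated)
Conditions: n-BuLi (1.05 equiv), THF, −78 °C; then cannulation into 9, THF, −78 °C; aq. NH4Cl at −78 °C
Reagents that add atoms: none
Why: 1,2-Addition of a lithium acetylide to one carbonyl of the symmetric dione at low temperature, where the alkoxide formed deactivates the second carbonyl; the new carbinol centre is uncontrolled and irrelevant because it becomes the C4 carbonyl.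

Step 10
Reactants: 20 2,5-bis(tert-butyldimethylsilyloxy)-8-hydroxy-8-[(3R)-6-methyl-3-(triethylsilyloxy)hept-5-en-1-yn-1-yl]bicyclo[4.2.0]octa-1,3,5-trien-7-one
Product: 23 5,8-bis(tert-butyldimethylsilyloxy)-2-[(1R)-4-methyl-1-(triethylsilyloxy)pent-3-en-1-yl]naphthalene-1,4-dione, via ketene 21 (not isolated), via diradical 22 (not isolated)
Conditions: p-xylene (0.01 M, degassed), 138 °C
Reagents that add atoms: none
Why: Moore rearrangement: thermal conrotatory 4π-electrocyclic opening of the strained four-membered ring of 20 cleaves the C7–C8 bond to give the ortho-quinoid (2-alkynylethenyl)ketene 21, the ketene carbon bonds to the distal alkyne carbon to give the aromatic naphthoxyl/C3 sigma,pi-diradical 22, and transfer of the hydroxyl hydrogen to the C3 radical gives quinone 23 without any oxidant. The closest known reaction type is the enyne-ketene cycloaromatization of 4-alkynyl-4-hydroxycyclobutenones and their benzo-fused congeners, a relative of the Myers–Saito cyclization. The quinone ring is closed in a 6-endo-dig mode by forming the C1(carbonyl)–C2 bond, driven by release of the cyclobutenone strain and recovery of benzene aromaticity. No stereocentre is created; the silyloxy-bearing carbon lies outside the reacting pi-system, so its R configuration should be carried through, and both carbinol epimers of 20 converge on 23. The step needs outward rotation of the hydroxyl group (so that the alkynyl group turns inward, next to the ketene) and 6-endo over 5-exo closure (which would give a 2-alkylideneindane-1,3-dione); the donor hydroxyl secures the first by torquoselectivity, and the alkyl-type substituent on the alkyne terminus, which cannot stabilize the exocyclic vinyl radical of the 5-exo path, secures the second. Regiochemistry is not an issue because dione 9 is symmetric, so either carbonyl leads to the same 2-substituted quinone.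

Step 11
Reactants: 23 5,8-bis(tert-butyldimethylsilyloxy)-2-[(1R)-4-methyl-1-(triethylsilyloxy)pent-3-en-1-yl]naphthalene-1,4-dione
Product: 24 5,8-dihydroxy-2-[(1R)-1-hydroxy-4-methylpent-3-en-1-yl]naphthalene-1,4-dione ((R)-shikonin)
Conditions: HF·pyridine, pyridine, THF, 0 °C to rt
Reagents that add atoms: none
Why: Fluoride cleavage of the two peri aryl silyl ethers and the secondary triethylsilyl ether under buffered, weakly acidic conditions avoids both base-induced racemization through the quinone methide tautomer and acid-induced cyclization onto the prenyl alkene.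

Step 12
Reactants: 25 but-3-yn-1-ol; 26 2-bromopropene
Product: 27 5-methylhex-5-en-3-yn-1-ol
Conditions: Pd(PPh3)2Cl2 (2 mol%), CuI (4 mol%), Et3N, THF, rt, sealed vessel
Reagents that add atoms: none
Why: Sonogashira coupling of a terminal alkyne with a vinyl bromide builds the conjugated enyne, and the free hydroxyl is tolerated.

Step 13
Reactants: 27 5-methylhex-5-en-3-yn-1-ol
Product: 28 (3Z)-5-methylhexa-3,5-dien-1-ol
Conditions: Zn dust activated with Cu(OAc)2 and AgNO3, MeOH–H2O 1:1, rt
Reagents that add atoms: none
Why: Boland reduction with Zn(Cu/Ag) reduces only conjugation-activated alkynes, by cis delivery of two hydrogens, so the Z-diene should form without over-reduction of the diene.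

Step 14
Reactants: 28 (3Z)-5-methylhexa-3,5-dien-1-ol
Product: 29 (3Z)-5-methylhexa-3,5-dienoic acid
Conditions: TEMPO (20 mol%), PhI(OAc)2 (2.2 equiv), MeCN–H2O 1:1, 0 °C to rt
Reagents that add atoms: water, O
Why: Oxoammonium (TEMPO/PhI(OAc)2) oxidation of the primary alcohol through the aldehyde hydrate runs under nearly neutral conditions, which should neither move the beta,gamma-double bond into conjugation nor scramble its Z geometry.

Step 15
Reactants: 24 5,8-dihydroxy-2-[(1R)-1-hydroxy-4-methylpent-3-en-1-yl]naphthalene-1,4-dione; 29 (3Z)-5-methylhexa-3,5-dienoic acid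
Product: 30 (1R)-1-(5,8-dihydroxy-1,4-dioxo-1,4-dihydronaphthalen-2-yl)-4-methylpent-3-en-1-yl (3Z)-5-methylhexa-3,5-dienoate
Conditions: DCC (1.3 equiv), DMAP (10 mol%), CH2Cl2, 0 °C, dark
Reagents that add atoms: none
Why: Steglich esterification should acylate only the side-chain alcohol, because the peri hydroxyls are locked in hydrogen bonds to the quinone carbonyls, and it proceeds with retention since the C–O bond of the stereocentre is not broken; low DMAP loading and 0 °C limit alpha-deprotonation of the activated acid.

**Compound list**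

1 | 2-bromo-1,4-dimethoxybenzene | COc1ccc(OC)c(Br)c1 | starting material
2 | 1,1-diethoxyethene | C=C(OCC)OCC | starting material
3 | 3,6-dimethoxybenzyne (3,6-dimethoxy-1,2-didehydrobenzene) | COC1=CC=C(OC)C#C1 | intermediate (not isolated)
4 | 7,7-diethoxy-2,5-dimethoxybicyclo[4.2.0]octa-1,3,5-triene | CCOC1(OCC)Cc2c(OC)ccc(OC)c21 | intermediate (not isolated)
5 | 2,5-dimethoxybicyclo[4.2.0]octa-1,3,5-trien-7-one | COc1ccc(OC)c2c1CC2=O | intermediate
6 | 8,8-dibromo-2,5-dimethoxybicyclo[4.2.0]octa-1,3,5-trien-7-one | COc1ccc(OC)c2c1C(Br)(Br)C2=O | intermediate (not isolated)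
7 | 2,5-dimethoxybicyclo[4.2.0]octa-1,3,5-triene-7,8-dione | COc1ccc(OC)c2c1C(=O)C2=O | intermediate
8 | 2,5-dihydroxybicyclo[4.2.0]octa-1,3,5-triene-7,8-dione | Oc1ccc(O)c2c1C(=O)C2=O | intermediate
9 | 2,5-bis(tert-butyldimethylsilyloxy)bicyclo[4.2.0]octa-1,3,5-triene-7,8-dione | CC(C)(C)[Si](C)(C)Oc1ccc(O[Si](C)(C)C(C)(C)C)c2c1C(=O)C2=O | intermediate
10 | 4-methylpent-3-enoic acid | CC(C)=CCC(=O)O | starting material
11 | 1-(1H-imidazol-1-yl)-4-methylpent-3-en-1-one | CC(C)=CCC(=O)n1ccnc1 | intermediate (not isolated)
12 | N-methoxy-N,4-dimethylpent-3-enamide | CC(C)=CCC(=O)N(C)OC | intermediate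
13 | ethynyltrimethylsilane | C#C[Si](C)(C)C | starting material
14 | lithium (trimethylsilyl)acetylide | [Li]C#C[Si](C)(C)C | intermediate (not isolated)
15 | 6-methyl-1-(trimethylsilyl)hept-5-en-1-yn-3-one | CC(C)=CCC(=O)C#C[Si](C)(C)C | intermediate
16 | (3R)-6-methyl-1-(trimethylsilyl)hept-5-en-1-yn-3-ol | O[C@H](CC=C(C)C)C#C[Si](C)(C)C | intermediate
17 | (3R)-6-methylhept-5-en-1-yn-3-ol | O[C@H](CC=C(C)C)C#C | intermediate (not isolated)
18 | triethyl{[(3R)-6-methylhept-5-en-1-yn-3-yl]oxy}silane | CC[Si](CC)(CC)O[C@H](CC=C(C)C)C#C | intermediate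
19 | lithium (3R)-6-methyl-3-(triethylsilyloxy)hept-5-en-1-yn-1-ide | CC[Si](CC)(CC)O[C@H](CC=C(C)C)C#C[Li] | intermediate (not isolated)
20 | 2,5-bis(tert-butyldimethylsilyloxy)-8-hydroxy-8-[(3R)-6-methyl-3-(triethylsilyloxy)hept-5-en-1-yn-1-yl]bicyclo[4.2.0]octa-1,3,5-trien-7-one (both C8 epimers) | CC[Si](CC)(CC)O[C@H](CC=C(C)C)C#CC1(O)C(=O)c2c(O[Si](C)(C)C(C)(C)C)ccc(O[Si](C)(C)C(C)(C)C)c21 | intermediate
21 | {3,6-bis(tert-butyldimethylsilyloxy)-2-[(4R)-1-hydroxy-7-methyl-4-(triethylsilyloxy)oct-6-en-2-yn-1-ylidene]cyclohexa-3,5-dien-1-ylidene}methanone (ortho-quinoid ketene, alkynyl group turned toward the ketene) | CC[Si](CC)(CC)O[C@H](CC=C(C)C)C#C/C(O)=C1\C(=C=O)C(O[Si](C)(C)C(C)(C)C)=CC=C1O[Si](C)(C)C(C)(C)C | intermediate (not isolated)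
22 | 5,8-bis(tert-butyldimethylsilyloxy)-4-hydroxy-2-[(1R)-4-methyl-1-(triethylsilyloxy)pent-3-en-1-yl]naphthalen-1-oxyl-3-yl diradical | CC[Si](CC)(CC)O[C@H](CC=C(C)C)c1[c]c(O)c2c(O[Si](C)(C)C(C)(C)C)ccc(O[Si](C)(C)C(C)(C)C)c2c1[O] | intermediate (not isolated)
23 | 5,8-bis(tert-butyldimethylsilyloxy)-2-[(1R)-4-methyl-1-(triethylsilyloxy)pent-3-en-1-yl]naphthalene-1,4-dione | CC[Si](CC)(CC)O[C@H](CC=C(C)C)C1=CC(=O)c2c(O[Si](C)(C)C(C)(C)C)ccc(O[Si](C)(C)C(C)(C)C)c2C1=O | intermediate
24 | 5,8-dihydroxy-2-[(1R)-1-hydroxy-4-methylpent-3-en-1-yl]naphthalene-1,4-dione ((R)-shikonin) | O[C@H](CC=C(C)C)C1=CC(=O)c2c(O)ccc(O)c2C1=O | intermediate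
25 | but-3-yn-1-ol | C#CCCO | starting material
26 | 2-bromopropene | C=C(C)Br | starting material
27 | 5-methylhex-5-en-3-yn-1-ol | C=C(C)C#CCCO | intermediate
28 | (3Z)-5-methylhexa-3,5-dien-1-ol | C=C(C)/C=C\CCO | intermediate
29 | (3Z)-5-methylhexa-3,5-dienoic acid | C=C(C)/C=C\CC(=O)O | intermediate
30 | (1R)-1-(5,8-dihydroxy-1,4-dioxo-1,4-dihydronaphthalen-2-yl)-4-methylpent-3-en-1-yl (3Z)-5-methylhexa-3,5-dienoate | C=C(C)/C=C\CC(=O)O[C@H](CC=C(C)C)C1=CC(=O)c2c(O)ccc(O)c2C1=O | target

**Step count and risks**

Total step count: 15. Longest linear sequence: 8 steps (steps 5, 6, 7, 8, 9, 10, 11, 15; the dione branch through steps 1–4 is equally long).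

Steps most likely to fail:

Step 10. Ketene 21 may close in the 5-exo mode, or diradical 22 may take hydrogen from the medium instead of from its own hydroxyl group, so that ring closure does not end cleanly in the quinone. The fallback sets out from alkyne 18 and dione 9 and comes back to the route at quinone 23. It replaces the alkyne by an alkene, so that the same ring closes by a concerted 6π-electrocyclization that has no 5-exo alternative. Hydrozirconation of 18 with Cp2Zr(H)Cl and iodinolysis with I2 should give triethyl{[(1E,3R)-1-iodo-6-methylhepta-1,5-dien-3-yl]oxy}silane F1. Iodine–lithium exchange (t-BuLi, Et2O, −78 °C) and addition to 9 should give 2,5-bis(tert-butyldimethylsilyloxy)-8-hydroxy-8-[(1E,3R)-6-methyl-3-(triethylsilyloxy)hepta-1,5-dien-1-yl]bicyclo[4.2.0]octa-1,3,5-trien-7-one F2. Heating in toluene opens the four-membered ring; the dienylketene electrocyclizes and tautomerizes to 5,8-bis(tert-butyldimethylsilyloxy)-2-[(1R)-4-methyl-1-(triethylsilyloxy)pent-3-en-1-yl]naphthalene-1,4-diol F3, and oxidation with Ag2O returns to 23.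

Step 2. Electrophilic bromination of the electron-rich dimethoxybenzene ring may compete with radical bromination of the CH2 group, or the gem-dibromide may resist hydrolysis. The fallback sets out from bromide 1 and comes back at dione 7; the two-carbon partner brings the dione oxidation level, so no bromination is needed. Methyl dimethoxyacetate is converted (LDA, TBSCl, THF, −78 °C) into tert-butyl(dimethyl)[(1,2,2-trimethoxyethenyl)oxy]silane F4. Aryne 3 is generated from 1 with lithium 2,2,6,6-tetramethylpiperidide (THF, −78 °C to rt) in the presence of F4, and [2+2] cycloaddition should give tert-butyl(dimethyl)[(2,5,7,8,8-pentamethoxybicyclo[4.2.0]octa-1,3,5-trien-7-yl)oxy]silane F5. Aqueous acid (H2SO4, THF–H2O) hydrolyses both ketal carbons to give 7.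

Step 15. In the carbodiimide/DMAP-activated acid, alpha-deprotonation may move the beta,gamma-double bond into conjugation and scramble the Z geometry before acyl transfer. The fallback sets out from acid 29 and alcohol 24 and comes back at target 30; it uses a thioester activated by a thiophilic metal, with no nucleophilic amine and no acylpyridinium ion. Acid 29 is converted under neutral redox-condensation conditions (2,2'-dipyridyl disulfide, PPh3, CH2Cl2, rt) into S-(pyridin-2-yl) (3Z)-5-methylhexa-3,5-dienethioate F6. F6 is then united with 24 under AgBF4 promotion (toluene, rt, 2,6-di-tert-butylpyridine as proton trap) to give 30.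

**Further compounds**

F1 | step 10 | triethyl{[(1E,3R)-1-iodo-6-methylhepta-1,5-dien-3-yl]oxy}silane | CC[Si](CC)(CC)O[C@H](CC=C(C)C)/C=C/I
F2 | step 10 | 2,5-bis(tert-butyldimethylsilyloxy)-8-hydroxy-8-[(1E,3R)-6-methyl-3-(triethylsilyloxy)hepta-1,5-dien-1-yl]bicyclo[4.2.0]octa-1,3,5-trien-7-one | CC[Si](CC)(CC)O[C@H](CC=C(C)C)/C=C/C1(O)C(=O)c2c(O[Si](C)(C)C(C)(C)C)ccc(O[Si](C)(C)C(C)(C)C)c21
F3 | step 10 | 5,8-bis(tert-butyldimethylsilyloxy)-2-[(1R)-4-methyl-1-(triethylsilyloxy)pent-3-en-1-yl]naphthalene-1,4-diol | CC[Si](CC)(CC)O[C@H](CC=C(C)C)c1cc(O)c2c(O[Si](C)(C)C(C)(C)C)ccc(O[Si](C)(C)C(C)(C)C)c2c1O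
F4 | step 2 | tert-butyl(dimethyl)[(1,2,2-trimethoxyethenyl)oxy]silane | COC(OC)=C(OC)O[Si](C)(C)C(C)(C)C
F5 | step 2 | tert-butyl(dimethyl)[(2,5,7,8,8-pentamethoxybicyclo[4.2.0]octa-1,3,5-trien-7-yl)oxy]silane | COc1ccc(OC)c2c1C(OC)(OC)C2(OC)O[Si](C)(C)C(C)(C)C
F6 | step 15 | S-(pyridin-2-yl) (3Z)-5-methylhexa-3,5-dienethioate | C=C(C)/C=C\CC(=O)Sc1ccccn1
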